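**Assumption:** the SMILES is read as the (1S,2R,1′S)-isomer with the C1 side chain and the C2 hydroxyl cis on the tetralin; 6,7-dimethoxy-2-tetralone and 4-ethynylphenol are taken as commercial.

## Retrosynthetic overview

- Target ⇐ global desilylation of a bis-TBS ether (last step, fluoride only, no acid).
- C1′–C2′ bond and C1′ stereocenter ⇐ new redox-neutral nickel-catalysed coupling of a tetralin-1-ylmethanol with a terminal arylacetylene (aldehyde formed and consumed on the metal).
- Tetralinylmethanol ⇐ cis-β-hydroxy ester (silylation, ester reduction); C1 and C2 are set together by transfer hydrogenation of a 2-tetralone-1-carboxylate with dynamic kinetic resolution.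
- β-Keto ester ⇐ C1-methoxycarbonylation of 6,7-dimethoxy-2-tetralone; alkyne ⇐ silylation of 4-ethynylphenol.
- Ring order: the tetralin and the phenol ring are both bought intact; no ring is formed in the route.

## Route

Step 1
Reactants: 1 6,7-dimethoxy-3,4-dihydronaphthalen-2(1H)-one (6,7-dimethoxy-2-tetralone)
Product: 2 methyl 6,7-dimethoxy-2-oxo-1,2,3,4-tetrahydronaphthalene-1-carboxylate (racemic, C1 labile, largely enol)
Conditions: NaH (2.2 equiv), (MeO)2CO (5 equiv), THF, 65 °C; then aq. HCl, 0 °C
Reagents that add atoms: dimethyl carbonate COC(=O)OC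
Why: Crossed Claisen-type C-acylation in which the conjugated, more acidic benzylic C1 enolate of the 2-tetralone is acylated and the product is trapped as its stabilised β-keto ester enolate, which drives C1 regioselectivity; no stereocenter is fixed because C1 stays labile.

Step 2
Reactants: 2 methyl 6,7-dimethoxy-2-oxo-1,2,3,4-tetrahydronaphthalene-1-carboxylate
Product: 3 methyl (1S,2R)-2-hydroxy-6,7-dimethoxy-1,2,3,4-tetrahydronaphthalene-1-carboxylate (cis)
Conditions: RuCl[(R,R)-TsDPEN](p-cymene) (2 mol %), HCO2H/Et3N (5:2), DMF, 40 °C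
Reagents that add atoms: none
Why: Noyori–Ikariya asymmetric transfer hydrogenation with dynamic kinetic resolution: C1 racemises fast through the enol, outer-sphere hydride delivery occurs anti to the pseudoaxial C1 ester (hence cis), and the (R,R)-catalyst is expected to attack the C2 Si face with the sp2-rich C1 branch in the arene-side position taken by the aryl group of aryl ketones, giving 2R and therefore 1S.

Step 3
Reactants: 3 methyl (1S,2R)-2-hydroxy-6,7-dimethoxy-1,2,3,4-tetrahydronaphthalene-1-carboxylate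
Product: 4 methyl (1S,2R)-2-[(tert-butyldimethylsilyl)oxy]-6,7-dimethoxy-1,2,3,4-tetrahydronaphthalene-1-carboxylate
Conditions: TBSOTf (1.3 equiv), 2,6-lutidine (2 equiv), CH2Cl2, −78 to 0 °C
Reagents that add atoms: tert-butyldimethylsilyl trifluoromethanesulfonate CC(C)(C)[Si](C)(C)OS(=O)(=O)C(F)(F)F
Why: Standard silyl ether formation with a silyl triflate and a hindered weak base, which neither epimerises the α-aryl ester centre nor eliminates the β-oxygen.

Step 4
Reactants: 4 methyl (1S,2R)-2-[(tert-butyldimethylsilyl)oxy]-6,7-dimethoxy-1,2,3,4-tetrahydronaphthalene-1-carboxylate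
Product: 5 [(1R,2R)-2-[(tert-butyldimethylsilyl)oxy]-6,7-dimethoxy-1,2,3,4-tetrahydronaphthalen-1-yl]methanol
Conditions: i-Bu2AlH (3 equiv), CH2Cl2, −78 to 0 °C; aq. KNaC4H4O6 work-up
Reagents that add atoms: none
Why: Hydride reduction of the ester to the primary alcohol under non-basic aluminium alkoxide conditions, so C1 is not epimerised and the silyl group does not migrate (the C1 descriptor changes to R only through CIP priorities).

Step 5
Reactants: 6 4-ethynylphenol
Product: 7 tert-butyl(4-ethynylphenoxy)dimethylsilane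
Conditions: TBSCl (1.1 equiv), imidazole (2 equiv), DMF, rt
Reagents that add atoms: tert-butyldimethylsilyl chloride CC(C)(C)[Si](C)(C)Cl
Why: Routine phenol silylation (Corey conditions) that masks the acidic O–H before the nickel step.

Step 6
Reactants: 5 [(1R,2R)-2-[(tert-butyldimethylsilyl)oxy]-6,7-dimethoxy-1,2,3,4-tetrahydronaphthalen-1-yl]methanol; 7 tert-butyl(4-ethynylphenoxy)dimethylsilane
Product: 9 (1S,2E)-1-[(1R,2R)-2-[(tert-butyldimethylsilyl)oxy]-6,7-dimethoxy-1,2,3,4-tetrahydronaphthalen-1-yl]-3-[4-[(tert-butyldimethylsilyl)oxy]phenyl]prop-2-en-1-ol, via nickel-bound aldehyde 8 (not isolated)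
Conditions: Ni(cod)2 (10 mol %), IMes (1,3-dimesitylimidazol-2-ylidene, 10 mol %), toluene, 60 °C, 7 (1.4 equiv) added by syringe pump over 8 h
Reagents that add atoms: none
Why: Proposed new method: a zerovalent nickel/NHC redox-neutral (hydrogen auto-transfer) coupling of an α-stereogenic aliphatic primary alcohol with a terminal arylacetylene, in which a little 7 first accepts hydrogen to give nickel-bound aldehyde 8, then 8 and the alkyne undergo oxidative cyclisation (C–C bond at the terminal alkyne carbon, aryl carbon on nickel) to an oxanickelacyclopentene, the O–H of a second molecule of 5 opens the Ni–O bond, β-hydride elimination regenerates bound 8 and C–H reductive elimination puts hydrogen cis to the carbinol carbon (hence E), with C1′ set in the oxidative cyclisation by Felkin–Anh attack anti to the C2 branch carrying the bulky OTBS group (this gives 1′S) and with the neutral, base-free, metal-bound aldehyde protecting C1 from epimerisation and β-elimination; the closest known reaction types are the nickel/NHC redox-neutral couplings of simple alcohols with internal alkynes and the nickel-catalysed aldehyde–alkyne reductive couplings with silanes, neither shown for a terminal aryl alkyne with a chiral β-silyloxy alcohol.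

Step 7
Reactants: 9 (1S,2E)-1-[(1R,2R)-2-[(tert-butyldimethylsilyl)oxy]-6,7-dimethoxy-1,2,3,4-tetrahydronaphthalen-1-yl]-3-[4-[(tert-butyldimethylsilyl)oxy]phenyl]prop-2-en-1-ol
Product: 10 (1S,2R)-1-[(1S,2E)-1-hydroxy-3-(4-hydroxyphenyl)prop-2-en-1-yl]-6,7-dimethoxy-1,2,3,4-tetrahydronaphthalen-2-ol
Conditions: Bu4NF (2.5 equiv), AcOH (2.5 equiv), THF, 0 °C to rt
Reagents that add atoms: none
Why: Fluoride-mediated cleavage of the aryl and the secondary silyl ether under acetate buffering, which avoids the acid that would ionise the 4-hydroxycinnamyl alcohol and leaves all three stereocenters and the E-alkene untouched.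

## Compound list

1 | 6,7-dimethoxy-3,4-dihydronaphthalen-2(1H)-one | COc1cc2c(cc1OC)CC(=O)CC2 | starting material
2 | methyl 6,7-dimethoxy-2-oxo-1,2,3,4-tetrahydronaphthalene-1-carboxylate (racemic, C1 labile) | COC(=O)C1C(=O)CCc2cc(OC)c(OC)cc21 | intermediate
3 | methyl (1S,2R)-2-hydroxy-6,7-dimethoxy-1,2,3,4-tetrahydronaphthalene-1-carboxylate | COc1cc2c(cc1OC)[C@H](C(=O)OC)[C@H](O)CC2 | intermediate
4 | methyl (1S,2R)-2-[(tert-butyldimethylsilyl)oxy]-6,7-dimethoxy-1,2,3,4-tetrahydronaphthalene-1-carboxylate | COc1cc2c(cc1OC)[C@H](C(=O)OC)[C@H](O[Si](C)(C)C(C)(C)C)CC2 | intermediate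
5 | [(1R,2R)-2-[(tert-butyldimethylsilyl)oxy]-6,7-dimethoxy-1,2,3,4-tetrahydronaphthalen-1-yl]methanol | COc1cc2c(cc1OC)[C@H](CO)[C@H](O[Si](C)(C)C(C)(C)C)CC2 | intermediate
6 | 4-ethynylphenol | C#Cc1ccc(O)cc1 | starting material
7 | tert-butyl(4-ethynylphenoxy)dimethylsilane | C#Cc1ccc(O[Si](C)(C)C(C)(C)C)cc1 | intermediate
8 | (1S,2R)-2-[(tert-butyldimethylsilyl)oxy]-6,7-dimethoxy-1,2,3,4-tetrahydronaphthalene-1-carbaldehyde (nickel-bound, not isolated) | COc1cc2c(cc1OC)[C@H](C=O)[C@H](O[Si](C)(C)C(C)(C)C)CC2 | intermediate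
9 | (1S,2E)-1-[(1R,2R)-2-[(tert-butyldimethylsilyl)oxy]-6,7-dimethoxy-1,2,3,4-tetrahydronaphthalen-1-yl]-3-[4-[(tert-butyldimethylsilyl)oxy]phenyl]prop-2-en-1-ol | COc1cc2c(cc1OC)[C@H]([C@@H](O)/C=C/c1ccc(O[Si](C)(C)C(C)(C)C)cc1)[C@H](O[Si](C)(C)C(C)(C)C)CC2 | intermediate
10 | (1S,2R)-1-[(1S,2E)-1-hydroxy-3-(4-hydroxyphenyl)prop-2-en-1-yl]-6,7-dimethoxy-1,2,3,4-tetrahydronaphthalen-2-ol | COc1cc2c(cc1OC)[C@H]([C@@H](O)/C=C/c1ccc(O)cc1)[C@H](O)CC2 | target

## Step count

Total steps: 7. Longest linear sequence: 6 steps (steps 1, 2, 3, 4, 6, 7).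

## Three steps most likely to fail

**Step 6 (the proposed new step).** The risks are cyclotrimerisation or dimerisation of the terminal alkyne on nickel, slow dehydrogenation of the hindered aliphatic alcohol, nickel insertion into the allylic C–O bond of 9, and insufficient diastereoselectivity at C1′. The fallback uses known chemistry, sets out from 5 and 7 and comes back at 9. Alcohol 5 is oxidised with Dess–Martin periodinane and NaHCO3 in CH2Cl2 at 0 °C to aldehyde 8, which is filtered through a short silica pad and used at once. Alkyne 7 is hydrozirconated with Cp2Zr(H)Cl in CH2Cl2 at rt to chloro[(E)-2-[4-[(tert-butyldimethylsilyl)oxy]phenyl]ethenyl]zirconocene F3. This is transmetalated with Me2Zn in toluene at −65 °C to [(E)-2-[4-[(tert-butyldimethylsilyl)oxy]phenyl]ethenyl](methyl)zinc F4. F4 is added to 8 in the presence of (−)-MIB (10 mol %) at −30 to 0 °C, a catalytic asymmetric alkenylzinc addition of the Oppolzer–Wipf kind. The ligand directs the alkenyl group to the aldehyde Si face, which is the 1′S product and matches the Felkin preference, so 9 is obtained under ligand control.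

**Step 2.** The sense and level of induction of the transfer hydrogenation on this non-aryl ketone are not secured by a close precedent, and the cis/trans ratio may be modest. The fallback sets out from 2 and comes back at 3. Keto ester 2 is reduced with NaBH4 in MeOH at −40 °C, and the racemic cis-hydroxy ester methyl (1RS,2SR)-2-hydroxy-6,7-dimethoxy-1,2,3,4-tetrahydronaphthalene-1-carboxylate F1 is separated from the trans isomer by chromatography. It is esterified with (S)-O-methylmandelic acid (DCC, DMAP, CH2Cl2), and the diastereomers are separated by chromatography or crystallisation to give methyl (1S,2R)-6,7-dimethoxy-2-[[(2S)-2-methoxy-2-phenylacetyl]oxy]-1,2,3,4-tetrahydronaphthalene-1-carboxylate F2. Its mandelate is removed with K2CO3 in MeOH at 0 °C to return 3 (classical resolution in place of the catalytic dynamic kinetic resolution).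

**Step 7.** The secondary TBS ether next to the C1 branch may need forcing fluoride treatment, and the 4-hydroxycinnamyl alcohol can ionise or cyclise onto C3′ under such conditions. The fallback changes the protecting-group plan, sets out from 3 and comes back at 10. Hydroxy ester 3 is silylated with TESOTf and 2,6-lutidine to methyl (1S,2R)-6,7-dimethoxy-2-[(triethylsilyl)oxy]-1,2,3,4-tetrahydronaphthalene-1-carboxylate F5. This is reduced with i-Bu2AlH to [(1R,2R)-6,7-dimethoxy-2-[(triethylsilyl)oxy]-1,2,3,4-tetrahydronaphthalen-1-yl]methanol F6. F6 is coupled with 7 as in step 6 to (1S,2E)-3-[4-[(tert-butyldimethylsilyl)oxy]phenyl]-1-[(1R,2R)-6,7-dimethoxy-2-[(triethylsilyl)oxy]-1,2,3,4-tetrahydronaphthalen-1-yl]prop-2-en-1-ol F7. The labile triethylsilyl ether and the aryl silyl ether are then removed together with Bu4NF and AcOH in THF at −20 °C to give 10.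

## Further compounds

F1 | step 2 | methyl (1RS,2SR)-2-hydroxy-6,7-dimethoxy-1,2,3,4-tetrahydronaphthalene-1-carboxylate (racemic cis, both enantiomers shown) | COc1cc2c(cc1OC)[C@H](C(=O)OC)[C@H](O)CC2.COc1cc2c(cc1OC)[C@@H](C(=O)OC)[C@@H](O)CC2
F2 | step 2 | methyl (1S,2R)-6,7-dimethoxy-2-[[(2S)-2-methoxy-2-phenylacetyl]oxy]-1,2,3,4-tetrahydronaphthalene-1-carboxylate | COc1cc2c(cc1OC)[C@H](C(=O)OC)[C@H](OC(=O)[C@@H](OC)c1ccccc1)CC2
F3 | step 6 | chloro[(E)-2-[4-[(tert-butyldimethylsilyl)oxy]phenyl]ethenyl]zirconocene | Cl[Zr+2]/C=C/c1ccc(O[Si](C)(C)C(C)(C)C)cc1.c1cc[cH-]c1.c1cc[cH-]c1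
F4 | step 6 | [(E)-2-[4-[(tert-butyldimethylsilyl)oxy]phenyl]ethenyl](methyl)zinc | C[Zn]/C=C/c1ccc(O[Si](C)(C)C(C)(C)C)cc1
F5 | step 7 | methyl (1S,2R)-6,7-dimethoxy-2-[(triethylsilyl)oxy]-1,2,3,4-tetrahydronaphthalene-1-carboxylate | COc1cc2c(cc1OC)[C@H](C(=O)OC)[C@H](O[Si](CC)(CC)CC)CC2
F6 | step 7 | [(1R,2R)-6,7-dimethoxy-2-[(triethylsilyl)oxy]-1,2,3,4-tetrahydronaphthalen-1-yl]methanol | COc1cc2c(cc1OC)[C@H](CO)[C@H](O[Si](CC)(CC)CC)CC2
F7 | step 7 | (1S,2E)-3-[4-[(tert-butyldimethylsilyl)oxy]phenyl]-1-[(1R,2R)-6,7-dimethoxy-2-[(triethylsilyl)oxy]-1,2,3,4-tetrahydronaphthalen-1-yl]prop-2-en-1-ol | COc1cc2c(cc1OC)[C@H]([C@@H](O)/C=C/c1ccc(O[Si](C)(C)C(C)(C)C)cc1)[C@H](O[Si](CC)(CC)CC)CC2
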